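**Plan**

1. Retrosynthesis: the four phenol silyl ethers and the C8 oxidation level are adjusted last. The C2–C3 bond of the bicyclo[3.2.1]oct-3-ene-2,8-dione is then cut, so that C3 becomes a methyl group on C4 and C2 a lactone carbonyl, with a ring oxygen in place of C3 (a 3-oxabicyclo[3.2.1]octan-2-one).
2. Further cuts: C1–C2 (C2 from carbonyldiimidazole), C4–C5 (aldol with a 4-arylbut-3-en-2-one), then the C6–aryl and C7–aryl bonds, back to (R)-4-silyloxycyclopentenone.
3. Forward: the five-membered ring is bought; aryl at C7, aryl at C6 and the side chain at C5 are added; the six-membered lactone ring closes by C-acylation at C1; the carbocyclic six-membered ring closes by exchange of the ring oxygen for carbon.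
4. Enabling feature: C4 carries the ring oxygen of the six-membered lactone, a methyl group and the styryl group. The C4–O bond therefore ionizes to a cation delocalized through the styryl carbons into the para-oxygenated ring. Loss of a methyl proton gives a diene whose terminus (future C3) sits next to the C2 acyl group, which the lactone has fixed cis on the five-membered ring.
5. Stereochemistry: C7 from the (R)-silyloxy enone (anti addition, then relay), C6 anti to C7, C5 anti to C6, C1 cis to C5 through the tether. C4 (lactones) and C8 (carbinols) are transient.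

Key step: step 8

Remarks on the chemistry: locants C1–C8 are those of the target's bicyclo[3.2.1]octane skeleton (C1, C5 bridgeheads; C2, C8 carbonyls; C3=C4; C6, C7 aryl-bearing) and are used for the corresponding atoms of all earlier intermediates (O3 in the lactones). C4 of compounds 14–19 and C8 of compounds 18–22 are carried as epimer mixtures and are left undefined in the SMILES; both centers are erased later.

**Route**

Step 1
Reactants: 1 4-bromophenol
Product: 2 (4-bromophenoxy)triisopropylsilane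
Conditions: i-Pr3SiCl, imidazole, DMF, rt
Reagents that add atoms: triisopropylsilyl chloride CC(C)[Si](Cl)(C(C)C)C(C)C
Why: Standard silylation of a phenol; the bulky triisopropylsilyl ether should survive organomagnesium chemistry, amide base and the acidic key step.

Step 2
Reactants: 3 5-bromobenzene-1,3-diol
Product: 4 1-bromo-3,5-bis(triisopropylsilyloxy)benzene
Conditions: i-Pr3SiCl (2.3 equiv), imidazole, DMF, rt
Reagents that add atoms: triisopropylsilyl chloride CC(C)[Si](Cl)(C(C)C)C(C)C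
Why: Double phenol silylation; the two bulky silyl ethers also shield the ring positions ortho to the later ring attachment against electrophiles.

Step 3
Reactants: 5 (E)-4-(4-hydroxyphenyl)but-3-en-2-one
Product: 6 (E)-4-[4-(triisopropylsilyloxy)phenyl]but-3-en-2-one
Conditions: i-Pr3SiCl, imidazole, CH2Cl2, rt
Reagents that add atoms: triisopropylsilyl chloride CC(C)[Si](Cl)(C(C)C)C(C)C
Why: Phenol silylation under non-nucleophilic conditions that leave the enone untouched.

Step 4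
Reactants: 2 (4-bromophenoxy)triisopropylsilane; 7 (R)-4-(tert-butyldimethylsilyloxy)cyclopent-2-en-1-one
Product: 10 (R)-4-[4-(triisopropylsilyloxy)phenyl]cyclopent-2-en-1-one, via aryl Grignard reagent 8 (not isolated), via trans silyloxy ketone 9 (not isolated)
Conditions: 2, Mg turnings, THF, 45 °C; CuBr·SMe2 (10 mol %), 7, THF, −78 °C; NH4Cl (aq); crude 9, DBU, CH2Cl2, −20 °C, short contact
Reagents that add atoms: none
Why: Copper-catalyzed conjugate addition should occur anti to the silyloxy group, and E1cB loss of silanolate then moves the enone, so the C7 stereocenter is set by the stereocenter of 7 (addition–elimination chirality relay).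

Step 5
Reactants: 4 1-bromo-3,5-bis(triisopropylsilyloxy)benzene; 10 (R)-4-[4-(triisopropylsilyloxy)phenyl]cyclopent-2-en-1-one; 6 (E)-4-[4-(triisopropylsilyloxy)phenyl]but-3-en-2-one; 11 1,1'-carbonyldiimidazole
Product: 15 (3E)-2-[(1S,2S,3R)-2-[3,5-bis(triisopropylsilyloxy)phenyl]-5-oxo-3-[4-(triisopropylsilyloxy)phenyl]cyclopentyl]-4-[4-(triisopropylsilyloxy)phenyl]but-3-en-2-yl 1H-imidazole-1-carboxylate, via aryl Grignard reagent 12 (not isolated), via bromomagnesium enolate 13 (not isolated), via bromomagnesium aldolate 14 (not isolated)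
Conditions: 4, Mg turnings, THF, 45 °C; CuBr·SMe2 (10 mol %), 10, THF, −78 °C; then 6, −78 °C, 30 min; then 11, −78 → −20 °C; NH4Cl (aq); quick filtration through neutral alumina, used at once
Reagents that add atoms: none
Why: Conjugate addition–enolate trapping (three-component coupling): the aryl group should add anti to the C7 aryl (sets C6) and the regiodefined enolate should add 1,2 to the ketone of 6 anti to the new C6 aryl (sets C5), this being the kinetic mode at −78 °C; O-acylation of the tertiary alkoxide in the flask should block retro-aldol.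

Step 6
Reactants: 15 the imidazole-1-carboxylate from step 5
Product: 17 (1S,5S,6S,7S)-6-[3,5-bis(triisopropylsilyloxy)phenyl]-4-methyl-7-[4-(triisopropylsilyloxy)phenyl]-4-[(E)-2-[4-(triisopropylsilyloxy)phenyl]ethenyl]-3-oxabicyclo[3.2.1]octane-2,8-dione, via lithium enolate 16 (not isolated)
Conditions: LiN(SiMe3)2 (1.1 equiv), THF, −78 → −30 °C; NH4Cl (aq)
Reagents that add atoms: none
Why: Kinetic deprotonation at the unhindered C1 methylene and intramolecular Claisen-type C-acylation by the alkoxycarbonylimidazole should close the six-membered lactone; the tether from C5 forces the new C1–C2 bond cis to the C5 side chain, and the imidazolide released can return any O-acylated material.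

Step 7
Reactants: 17 the bridged keto lactone from step 6
Product: 18 (1S,5R,6S,7S)-6-[3,5-bis(triisopropylsilyloxy)phenyl]-8-hydroxy-4-methyl-7-[4-(triisopropylsilyloxy)phenyl]-4-[(E)-2-[4-(triisopropylsilyloxy)phenyl]ethenyl]-3-oxabicyclo[3.2.1]octan-2-one
Conditions: NaBH4, CeCl3·7H2O, MeOH/THF, −60 °C
Reagents that add atoms: none
Why: The strained bridging ketone should be reduced much faster than the lactone; the carbinol level at C8 is needed so that ring opening in step 8 does not give a β-keto acid or an enolizable C5, and either C8 epimer serves.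

Step 8
Reactants: 18 the hydroxy lactone from step 7
Product: 22 (1S,5S,6S,7S)-6-[3,5-bis(triisopropylsilyloxy)phenyl]-8-hydroxy-7-[4-(triisopropylsilyloxy)phenyl]-4-[(E)-2-[4-(triisopropylsilyloxy)phenyl]ethenyl]bicyclo[3.2.1]oct-3-en-2-one, via lactone trifluoroacetate 19 (not isolated), via dienyl mixed anhydride 20 (not isolated), via dienone trifluoroacetate 21 (not isolated)
Conditions: (CF3CO)2O (6 equiv), CH2Cl2 (0.01 M), 0 °C, 15 min; CF3SO3H (10 mol %), −40 → 0 °C; then MeOH, NaHCO3, 0 °C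
Reagents that add atoms: none
Why: After trifluoroacetylation of the C8 hydroxyl, acid cleaves the C4–O bond of the lactone to a tertiary cation delocalized through the styryl carbons into the para-silyloxyphenyl ring, while the freed C2 carboxyl becomes a mixed trifluoroacetic anhydride (acylium equivalent). Loss of a proton from the C4 methyl gives a 2-substituted 1-aryl-1,3-diene whose CH2 terminus (C3) attacks the C2 acyl carbon, and the regenerated C4 cation loses the now acidic C3 proton to give the cross-conjugated dienone, so that the ring oxygen is exchanged for carbon. The closest known reaction type is the rearrangement of γ- and δ-lactones to cyclopentenones and cyclohexenones in polyphosphoric acid or P2O5/MeSO3H, together with the trifluoroacetic anhydride cyclization of alkenoic acids (Kondakov-type olefin acylation). The six-membered carbocycle, and with it the seven-membered ring of the bicyclo[3.2.1]octene, closes by 6-endo-trig attack of the diene terminus on the acyl carbon. No new stereocenter is formed: C1 and C5 keep the cis relation fixed by the lactone, C6 and C7 are untouched, and the C4 epimers converge because C4 becomes trigonal. The step needs acylation at the diene terminus and no epimerization at C5; the terminus is the most nucleophilic and least hindered site and the only one giving a six-membered ring with a fully delocalized cation, the C6 aryl is trans to both reacting groups, the C7 aryl can only be attacked meta to its oxygen, and high dilution at low temperature should suppress intermolecular paths.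

Step 9
Reactants: 22 the hydroxy dienone from step 8
Product: 23 (1R,5S,6S,7S)-6-[3,5-bis(triisopropylsilyloxy)phenyl]-7-[4-(triisopropylsilyloxy)phenyl]-4-[(E)-2-[4-(triisopropylsilyloxy)phenyl]ethenyl]bicyclo[3.2.1]oct-3-ene-2,8-dione
Conditions: Dess–Martin periodinane, NaHCO3, CH2Cl2, 0 °C → rt
Reagents that add atoms: none
Why: Neutral oxidation of the secondary C8 carbinol; both C8 epimers converge, and the bridgeheads next to the new ketone cannot enolize, so C1 and C5 are safe.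

Step 10
Reactants: 23 the tetrasilyl dione from step 9
Product: 24 (1R,5S,6S,7S)-6-(3,5-dihydroxyphenyl)-7-(4-hydroxyphenyl)-4-[(E)-2-(4-hydroxyphenyl)ethenyl]bicyclo[3.2.1]oct-3-ene-2,8-dione
Conditions: Bu4NF (5 equiv), AcOH (5 equiv), THF, 0 °C
Reagents that add atoms: none
Why: Acetic acid-buffered fluoride should cleave the four aryl silyl ethers without base-induced retro-Claisen opening of the non-enolizable 1,3-diketone.

**Compound list**

1 | 4-bromophenol | Oc1ccc(Br)cc1 | starting material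
2 | (4-bromophenoxy)triisopropylsilane | Brc1ccc(O[Si](C(C)C)(C(C)C)C(C)C)cc1 | intermediate
3 | 5-bromobenzene-1,3-diol | Oc1cc(O)cc(Br)c1 | starting material
4 | 1-bromo-3,5-bis(triisopropylsilyloxy)benzene | Brc1cc(O[Si](C(C)C)(C(C)C)C(C)C)cc(O[Si](C(C)C)(C(C)C)C(C)C)c1 | intermediate
5 | (E)-4-(4-hydroxyphenyl)but-3-en-2-one | CC(=O)/C=C/c1ccc(O)cc1 | starting material
6 | (E)-4-[4-(triisopropylsilyloxy)phenyl]but-3-en-2-one | CC(=O)/C=C/c1ccc(O[Si](C(C)C)(C(C)C)C(C)C)cc1 | intermediate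
7 | (R)-4-(tert-butyldimethylsilyloxy)cyclopent-2-en-1-one | O=C1C=C[C@H](O[Si](C)(C)C(C)(C)C)C1 | starting material
8 | [4-(triisopropylsilyloxy)phenyl]magnesium bromide | Br[Mg]c1ccc(O[Si](C(C)C)(C(C)C)C(C)C)cc1 | intermediate (not isolated)
9 | (3S,4R)-4-(tert-butyldimethylsilyloxy)-3-[4-(triisopropylsilyloxy)phenyl]cyclopentan-1-one | O=C1C[C@@H](c2ccc(O[Si](C(C)C)(C(C)C)C(C)C)cc2)[C@H](O[Si](C)(C)C(C)(C)C)C1 | intermediate (not isolated)
10 | (R)-4-[4-(triisopropylsilyloxy)phenyl]cyclopent-2-en-1-one | O=C1C[C@@H](c2ccc(O[Si](C(C)C)(C(C)C)C(C)C)cc2)C=C1 | intermediate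
11 | 1,1'-carbonyldiimidazole | O=C(n1ccnc1)n1ccnc1 | starting material
12 | [3,5-bis(triisopropylsilyloxy)phenyl]magnesium bromide | Br[Mg]c1cc(O[Si](C(C)C)(C(C)C)C(C)C)cc(O[Si](C(C)C)(C(C)C)C(C)C)c1 | intermediate (not isolated)
13 | bromomagnesium (3S,4R)-3-[3,5-bis(triisopropylsilyloxy)phenyl]-4-[4-(triisopropylsilyloxy)phenyl]cyclopent-1-en-1-olate | Br[Mg]OC1=C[C@@H](c2cc(O[Si](C(C)C)(C(C)C)C(C)C)cc(O[Si](C(C)C)(C(C)C)C(C)C)c2)[C@H](c2ccc(O[Si](C(C)C)(C(C)C)C(C)C)cc2)C1 | intermediate (not isolated)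
14 | bromomagnesium alkoxide of the tertiary aldol (side chain on C5 trans to the C6 aryl; C4 epimer mixture) | Br[Mg]OC(C)(/C=C/c1ccc(O[Si](C(C)C)(C(C)C)C(C)C)cc1)[C@H]1C(=O)C[C@@H](c2ccc(O[Si](C(C)C)(C(C)C)C(C)C)cc2)[C@@H]1c1cc(O[Si](C(C)C)(C(C)C)C(C)C)cc(O[Si](C(C)C)(C(C)C)C(C)C)c1 | intermediate (not isolated)
15 | (3E)-2-[(1S,2S,3R)-2-[3,5-bis(triisopropylsilyloxy)phenyl]-5-oxo-3-[4-(triisopropylsilyloxy)phenyl]cyclopentyl]-4-[4-(triisopropylsilyloxy)phenyl]but-3-en-2-yl 1H-imidazole-1-carboxylate (C4 epimer mixture) | O=C(OC(C)(/C=C/c1ccc(O[Si](C(C)C)(C(C)C)C(C)C)cc1)[C@H]1C(=O)C[C@@H](c2ccc(O[Si](C(C)C)(C(C)C)C(C)C)cc2)[C@@H]1c1cc(O[Si](C(C)C)(C(C)C)C(C)C)cc(O[Si](C(C)C)(C(C)C)C(C)C)c1)n1ccnc1 | intermediate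
16 | lithium enolate of 15 (enolate toward C1) | [Li]OC1=C[C@@H](c2ccc(O[Si](C(C)C)(C(C)C)C(C)C)cc2)[C@H](c2cc(O[Si](C(C)C)(C(C)C)C(C)C)cc(O[Si](C(C)C)(C(C)C)C(C)C)c2)[C@H]1C(C)(/C=C/c1ccc(O[Si](C(C)C)(C(C)C)C(C)C)cc1)OC(=O)n1ccnc1 | intermediate (not isolated)
17 | (1S,5S,6S,7S)-6-[3,5-bis(triisopropylsilyloxy)phenyl]-4-methyl-7-[4-(triisopropylsilyloxy)phenyl]-4-[(E)-2-[4-(triisopropylsilyloxy)phenyl]ethenyl]-3-oxabicyclo[3.2.1]octane-2,8-dione (C6 aryl exo, C7 aryl endo; C4 epimer mixture) | O=C1OC(C)(/C=C/c3ccc(O[Si](C(C)C)(C(C)C)C(C)C)cc3)[C@H]2C(=O)[C@@H]1[C@@H](c3ccc(O[Si](C(C)C)(C(C)C)C(C)C)cc3)[C@@H]2c3cc(O[Si](C(C)C)(C(C)C)C(C)C)cc(O[Si](C(C)C)(C(C)C)C(C)C)c3 | intermediate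
18 | (1S,5R,6S,7S)-6-[3,5-bis(triisopropylsilyloxy)phenyl]-8-hydroxy-4-methyl-7-[4-(triisopropylsilyloxy)phenyl]-4-[(E)-2-[4-(triisopropylsilyloxy)phenyl]ethenyl]-3-oxabicyclo[3.2.1]octan-2-one (C4 and C8 epimer mixtures) | O=C1OC(C)(/C=C/c3ccc(O[Si](C(C)C)(C(C)C)C(C)C)cc3)[C@H]2C(O)[C@@H]1[C@@H](c3ccc(O[Si](C(C)C)(C(C)C)C(C)C)cc3)[C@@H]2c3cc(O[Si](C(C)C)(C(C)C)C(C)C)cc(O[Si](C(C)C)(C(C)C)C(C)C)c3 | intermediate
19 | C8 trifluoroacetate of lactone 18 | O=C1OC(C)(/C=C/c3ccc(O[Si](C(C)C)(C(C)C)C(C)C)cc3)[C@H]2C(OC(=O)C(F)(F)F)[C@@H]1[C@@H](c3ccc(O[Si](C(C)C)(C(C)C)C(C)C)cc3)[C@@H]2c3cc(O[Si](C(C)C)(C(C)C)C(C)C)cc(O[Si](C(C)C)(C(C)C)C(C)C)c3 | intermediate (not isolated)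
20 | ring-opened dienyl carboxylic trifluoroacetic anhydride (acyl group on C1 cis to the 1-aryl-1,3-dien-3-yl group on C5; C8 trifluoroacetate) | C=C(/C=C/c3ccc(O[Si](C(C)C)(C(C)C)C(C)C)cc3)[C@H]1C(OC(=O)C(F)(F)F)[C@@H](C(=O)OC(=O)C(F)(F)F)[C@@H](c3ccc(O[Si](C(C)C)(C(C)C)C(C)C)cc3)[C@@H]1c3cc(O[Si](C(C)C)(C(C)C)C(C)C)cc(O[Si](C(C)C)(C(C)C)C(C)C)c3 | intermediate (not isolated)
21 | C8 trifluoroacetate of dienone 22 | O=C1C=C(/C=C/c3ccc(O[Si](C(C)C)(C(C)C)C(C)C)cc3)[C@H]2C(OC(=O)C(F)(F)F)[C@@H]1[C@@H](c3ccc(O[Si](C(C)C)(C(C)C)C(C)C)cc3)[C@@H]2c3cc(O[Si](C(C)C)(C(C)C)C(C)C)cc(O[Si](C(C)C)(C(C)C)C(C)C)c3 | intermediate (not isolated)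
22 | (1S,5S,6S,7S)-6-[3,5-bis(triisopropylsilyloxy)phenyl]-8-hydroxy-7-[4-(triisopropylsilyloxy)phenyl]-4-[(E)-2-[4-(triisopropylsilyloxy)phenyl]ethenyl]bicyclo[3.2.1]oct-3-en-2-one (C8 epimer mixture) | O=C1C=C(/C=C/c3ccc(O[Si](C(C)C)(C(C)C)C(C)C)cc3)[C@H]2C(O)[C@@H]1[C@@H](c3ccc(O[Si](C(C)C)(C(C)C)C(C)C)cc3)[C@@H]2c3cc(O[Si](C(C)C)(C(C)C)C(C)C)cc(O[Si](C(C)C)(C(C)C)C(C)C)c3 | intermediate
23 | (1R,5S,6S,7S)-6-[3,5-bis(triisopropylsilyloxy)phenyl]-7-[4-(triisopropylsilyloxy)phenyl]-4-[(E)-2-[4-(triisopropylsilyloxy)phenyl]ethenyl]bicyclo[3.2.1]oct-3-ene-2,8-dione | O=C1C=C(/C=C/c3ccc(O[Si](C(C)C)(C(C)C)C(C)C)cc3)[C@H]2C(=O)[C@@H]1[C@@H](c3ccc(O[Si](C(C)C)(C(C)C)C(C)C)cc3)[C@@H]2c3cc(O[Si](C(C)C)(C(C)C)C(C)C)cc(O[Si](C(C)C)(C(C)C)C(C)C)c3 | intermediate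
24 | (1R,5S,6S,7S)-6-(3,5-dihydroxyphenyl)-7-(4-hydroxyphenyl)-4-[(E)-2-(4-hydroxyphenyl)ethenyl]bicyclo[3.2.1]oct-3-ene-2,8-dione | O=C1C=C(/C=C/c2ccc(O)cc2)[C@H]2C(=O)[C@@H]1[C@@H](c1ccc(O)cc1)[C@@H]2c1cc(O)cc(O)c1 | target

**Step count and risks**

Total steps: 10. Longest linear sequence: 8 (steps 1, 4, 5, 6, 7, 8, 9, 10).

Steps most likely to fail:

1. Step 8. The allyl cation may form before the acyl group is activated and lose the C5 proton instead of a methyl proton; re-protonation would then scramble C5 and let the cation alkylate the neighbouring dioxygenated ring, or silyl groups may be lost and the diene may oligomerize. The fallback sets out from 18 and forms the diene without a free cation. Silylation of the C8 hydroxyl (Et3SiCl, imidazole) should give the C8 triethylsilyl ether of the lactone F8. A palladium-catalyzed diene-forming elimination of the allylic lactone (Pd(PPh3)4, a zerovalent palladium complex, Et3N, dioxane, 80 °C) should open the ring to the dienyl carboxylic acid F9. 1-Chloro-N,N,2-trimethylprop-1-en-1-amine should convert it under neutral conditions into the acid chloride F10. This is cyclized with AgOSO2CF3 and 2,6-di-tert-butyl-4-methylpyridine in CH2Cl2 at −78 °C (intramolecular Kondakov-type acylation of the diene terminus, again forming C2–C3) to the C8 triethylsilyl ether of the dienone F11. Pyridinium p-toluenesulfonate in MeOH removes the alkyl silyl ether, and the route is rejoined at 22.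

2. Step 5. The hindered tertiary aldolate may revert faster than it is acylated, after which the enolate adds to the enone in the 1,4 sense. The fallback sets out from 10, with 4 and 6. Thiophenol (cat. Et3N) is added to 6 to give 4-(phenylsulfanyl)-4-[4-(triisopropylsilyloxy)phenyl]butan-2-one F1, a methyl ketone that cannot act as a Michael acceptor. Compound 10 is treated with Grignard reagent 12 (CuBr·SMe2, Me3SiCl, THF, −78 °C) to give the trimethylsilyl enol ether F2. A Mukaiyama aldol of F2 with F1 (TiCl4, CH2Cl2, −78 °C) should give the tertiary aldol F3 irreversibly as its titanium chelate. Oxidation (mCPBA, −78 °C) gives the sulfoxide F4, and thermal syn-elimination (toluene, NaHCO3, 90 °C) restores the (E)-styryl unit in the tertiary allylic alcohol F5. Deprotonation with MeMgBr (1 equiv, −78 °C) and acylation with 11 rejoin the route at 15.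

3. Step 6. Acylation may occur at the enolate oxygen (cyclic enol carbonate), or the carbamate may be lost by β-elimination after deprotonation at C5. The fallback sets out from 15 and blocks the enolate oxygen. Deprotonation with LiN(SiMe3)2 in the presence of Me3SiCl (internal quench, THF, −78 °C) should give the trimethylsilyl enol ether F6. N-Methylation of the imidazole ring (MeOSO2CF3, CH2Cl2, −40 °C) gives the acylimidazolium triflate F7. This should acylate the silyl enol ether at carbon only (Mukaiyama-type acylation) and rejoin the route at 17.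

**Further compounds**

F1 | step 5 | 4-(phenylsulfanyl)-4-[4-(triisopropylsilyloxy)phenyl]butan-2-one | CC(=O)CC(Sc1ccccc1)c1ccc(O[Si](C(C)C)(C(C)C)C(C)C)cc1
F2 | step 5 | trimethylsilyl enol ether of the trans-3,4-diaryl cyclopentanone (enol ether toward C5) | C[Si](C)(C)OC1=C[C@@H](c2cc(O[Si](C(C)C)(C(C)C)C(C)C)cc(O[Si](C(C)C)(C(C)C)C(C)C)c2)[C@H](c2ccc(O[Si](C(C)C)(C(C)C)C(C)C)cc2)C1
F3 | step 5 | tertiary aldol bearing the phenylsulfanyl side chain | CC(O)(CC(Sc1ccccc1)c1ccc(O[Si](C(C)C)(C(C)C)C(C)C)cc1)[C@H]1C(=O)C[C@@H](c2ccc(O[Si](C(C)C)(C(C)C)C(C)C)cc2)[C@@H]1c1cc(O[Si](C(C)C)(C(C)C)C(C)C)cc(O[Si](C(C)C)(C(C)C)C(C)C)c1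
F4 | step 5 | sulfoxide of F3 | CC(O)(CC(S(=O)c1ccccc1)c1ccc(O[Si](C(C)C)(C(C)C)C(C)C)cc1)[C@H]1C(=O)C[C@@H](c2ccc(O[Si](C(C)C)(C(C)C)C(C)C)cc2)[C@@H]1c1cc(O[Si](C(C)C)(C(C)C)C(C)C)cc(O[Si](C(C)C)(C(C)C)C(C)C)c1
F5 | step 5 | tertiary allylic alcohol (free aldol corresponding to 14) | CC(O)(/C=C/c1ccc(O[Si](C(C)C)(C(C)C)C(C)C)cc1)[C@H]1C(=O)C[C@@H](c2ccc(O[Si](C(C)C)(C(C)C)C(C)C)cc2)[C@@H]1c1cc(O[Si](C(C)C)(C(C)C)C(C)C)cc(O[Si](C(C)C)(C(C)C)C(C)C)c1
F6 | step 6 | trimethylsilyl enol ether of 15 (enol ether toward C1) | C[Si](C)(C)OC1=C[C@@H](c2ccc(O[Si](C(C)C)(C(C)C)C(C)C)cc2)[C@H](c2cc(O[Si](C(C)C)(C(C)C)C(C)C)cc(O[Si](C(C)C)(C(C)C)C(C)C)c2)[C@H]1C(C)(/C=C/c1ccc(O[Si](C(C)C)(C(C)C)C(C)C)cc1)OC(=O)n1ccnc1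
F7 | step 6 | 3-methylimidazolium triflate of F6 | C[Si](C)(C)OC1=C[C@@H](c2ccc(O[Si](C(C)C)(C(C)C)C(C)C)cc2)[C@H](c2cc(O[Si](C(C)C)(C(C)C)C(C)C)cc(O[Si](C(C)C)(C(C)C)C(C)C)c2)[C@H]1C(C)(/C=C/c1ccc(O[Si](C(C)C)(C(C)C)C(C)C)cc1)OC(=O)n1cc[n+](C)c1.[O-]S(=O)(=O)C(F)(F)F
F8 | step 8 | C8 triethylsilyl ether of lactone 18 | O=C1OC(C)(/C=C/c3ccc(O[Si](C(C)C)(C(C)C)C(C)C)cc3)[C@H]2C(O[Si](CC)(CC)CC)[C@@H]1[C@@H](c3ccc(O[Si](C(C)C)(C(C)C)C(C)C)cc3)[C@@H]2c3cc(O[Si](C(C)C)(C(C)C)C(C)C)cc(O[Si](C(C)C)(C(C)C)C(C)C)c3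
F9 | step 8 | ring-opened dienyl carboxylic acid (C8 triethylsilyl ether) | C=C(/C=C/c3ccc(O[Si](C(C)C)(C(C)C)C(C)C)cc3)[C@H]1C(O[Si](CC)(CC)CC)[C@@H](C(=O)O)[C@@H](c3ccc(O[Si](C(C)C)(C(C)C)C(C)C)cc3)[C@@H]1c3cc(O[Si](C(C)C)(C(C)C)C(C)C)cc(O[Si](C(C)C)(C(C)C)C(C)C)c3
F10 | step 8 | acid chloride of F9 | C=C(/C=C/c3ccc(O[Si](C(C)C)(C(C)C)C(C)C)cc3)[C@H]1C(O[Si](CC)(CC)CC)[C@@H](C(=O)Cl)[C@@H](c3ccc(O[Si](C(C)C)(C(C)C)C(C)C)cc3)[C@@H]1c3cc(O[Si](C(C)C)(C(C)C)C(C)C)cc(O[Si](C(C)C)(C(C)C)C(C)C)c3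
F11 | step 8 | C8 triethylsilyl ether of dienone 22 | O=C1C=C(/C=C/c3ccc(O[Si](C(C)C)(C(C)C)C(C)C)cc3)[C@H]2C(O[Si](CC)(CC)CC)[C@@H]1[C@@H](c3ccc(O[Si](C(C)C)(C(C)C)C(C)C)cc3)[C@@H]2c3cc(O[Si](C(C)C)(C(C)C)C(C)C)cc(O[Si](C(C)C)(C(C)C)C(C)C)c3
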